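## Structural features

The target is a germacrane-type sesquiterpene lactone, numbered here in the germacrane way: C1 carbinol, C4/C5 epoxide, C6 lactone carbinol, C7=C11 butenolide alkene, C12 lactone carbonyl, C13 acetoxymethyl, C8 methacrylate, C10 methyl. A ten-membered carbocycle (C1–C10) is fused at C6–C7 to a Δ7(11)-butenolide and carries a cis-4,5-epoxide with a methyl on C4. It bears three differentiated oxygens: a free secondary hydroxyl at C1, a methacrylate at C8 and a primary allylic acetate at C13. The six stereocentres form two groups: the contiguous triad C4–C5–C6 (4R,5S,6S) and, beyond the sp2 carbon C7, C8 (S), C10 (R) and C1 (S), with C10/C1 adjacent and C8/C10 in a 1,3-relationship. Fragile points are the epoxide (acid, Lewis acid, and base, because C6–H is the γ-hydrogen of the butenolide and its removal would open the oxirane), the allylic acetate, the reducible and polymerisable methacrylate, and possible acyl migration between O13 and O8. The real difficulty is the medium ring, whose closure costs entropy and transannular strain, combined with six stereocentres that cannot be set reliably on a flexible ten-membered ring. The key step exploits that C1 and C7 are separated by three carbons on one side (C8, C9, C10) and five on the other (C2–C6). They can therefore be the two carbons of a tetrasubstituted alkene shared by a cyclopentene (C7–C8–C9–C10–C1) and a cycloheptene (C1–C2–C3–C4–C5–C6–C7). Cleaving C1=C7 releases the ten-membered ring with a ketone at C1 (the future carbinol) and one at C7 (the acceptor for the butenolide, next to the C6 oxygen).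

## Logic of the disconnections

43 ⇒ 42. The C1–H bond is cut, so the carbinol goes back to the ketone. C1 arrives as a ketone from the key step, and keeping it at that level to the end leaves only O8 and O13 to tell apart during the acylations. The gain is one stereocentre and one protecting group fewer. The demand is a hydride reduction that spares butenolide, methacrylate, acetate and epoxide and attacks the correct face of a ten-membered ketone.

42 ⇒ 41 ⇒ 40 ⇒ 39. The O8–methacryloyl and then the O13–acetyl bonds are cut, and 40 is traced to 39. Neither ester would survive the reductive and fluoride steps before it, so both go on last. The gain is a single protecting-group type on both oxygens. The demand is discrimination between a primary allylic and a hindered secondary hydroxyl without acyl migration.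

39 ⇒ 37 ⇒ 35. The C7=C11 double bond is taken back to a β-hydroxy lactone, then the C7–C11 bond is cut with the C11 nucleophile tethered to O6 as an α-bromo ester. The C7 ketone lies next to the C6 oxygen, so the annulation becomes a five-membered closure that cannot reach the C1 ketone. The gain is removal of the lactone ring and of C11–C13. The demand is an enolate formed without base that adds faster than it loses its β-silyloxy group, and a dehydration that gives the conjugated isomer.

35 ⇒ 32 (key). C1 and C7 are reconnected as a C=C bond; the two ketones are the cleavage products of a tetrasubstituted ring-fusion alkene. This is the largest simplification of the plan: the ten-membered ring becomes a fused five/seven system made by ordinary ring closures, with five stereocentres held on small rings. The demand is that the alkene be the only ozone-sensitive site and that the diketone be kept neutral.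

32 ⇒ 27 + 31, and 31 ⇒ 29 ⇒ 28. The O6–acyl bond is cut. Placing the bromo ester before the cleavage spares the diketone two operations and a free α-ketol. 31 goes back by O-silylation and amine-to-bromide exchange. The demand is acylation of a hindered epoxy alcohol without alkoxide formation.

27 ⇒ 25. The C6–C7 bond is cut: an alkenyl metal at C7 adds to a C6 aldehyde. The C7 handle is the enol triflate of a ketone and the chromium–nickel reagent tolerates everything else. The gain is opening the seven-membered ring to a chain on the cyclopentene. The demand is attack on the aldehyde face anti to the epoxide C–O bond.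

25 ⇒ 24 ⇒ 23 ⇒ 22 ⇒ 14 + 20. After C6 is adjusted from aldehyde to silyl ether, the C2–C3 bond is cut by way of the C2=C3 alkene (olefination, then saturation). A direct sp3–sp3 union is not available because a carbanion at C3 would open the epoxide, whereas 20 has no α-hydrogen. The gain is two fragments of similar size. The demand is an ylide compatible with alkenyl triflate and silyl ether, and reduction of the disubstituted alkene only.

20 ⇒ 19 ⇒ 18 ⇒ 17 ⇒ 15 + 16. The epoxide C–O bonds are cut (asymmetric epoxidation of a Z allylic alcohol), then the C4=C5 bond (Z-selective olefination). The Z alkene encodes the cis-epoxide, and the olefination differentiates the C3 and C6 ends by construction. The gain is two achiral commercial pieces. The demand is high Z selectivity and enantiofacial control by the tartrate.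

14 ⇒ 13 ⇒ 12 ⇒ 11 ⇒ 10 ⇒ 9. C2 is adjusted (phosphonium from bromide from alcohol from ester) and the C8–H bond is cut, taking the carbinol back to an enone. A 1,3-cis relation on a cyclopentene is set most reliably by hydride delivery, here with catalyst control matched to the substrate. The demand is clean 1,2-reduction of a very electrophilic enone.

9 ⇒ 8 ⇒ 7 ⇒ 5. The O–S bond of the triflate and the C8–O bond are cut: 9 is the sulfonylated enol of a 1,2-dione that comes from γ-oxygenation of 5. The ketone carbon of 5 becomes C7 and its α'-carbon is C8. The demand is oxygenation at C8 and not at C1.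

5 ⇒ 3 ⇒ 1. The ketone comes from an isopropylidene alkene and the cyclopentane from ring contraction of 1, which supplies the C10 stereocentre. The only demand is that this remote stereocentre is carried unchanged.

## Other disconnections considered

Alternative 1: The cut is C6–C7 of the macrocycle together with the lactone O–C12 bond. In the forward step the open-chain Z β-triflyloxy enoate A2, with the C6 epoxy aldehyde at the other end, is treated with CrCl2 and catalytic NiCl2. The C7 alkenylchromium species adds to C6 and the C6 alkoxide closes onto the C12 ester, giving the protected core A1.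
- In its favour: one step forms the ten-membered ring, C6 and the butenolide, and the tetrasubstituted C7=C11 alkene is present from the start.
- Against it here: the macrocyclisation is at the most congested bond, with a fully substituted alkenyl metal flanked by the C8 ether. A2 needs a geometry-defined enol triflate of a β-keto ester with a β-alkoxy group that can eliminate. C4, C5, C8, C10 and C1 must all be set on a chain.
- Comparison: the bond formed and the organochromium mechanism are the same as in step 18 of the chosen plan. There, however, the addition closes a seven-membered ring and the ten-membered ring appears by scission, with no macrocyclisation entropy.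
- Equal or better: A1 carries C1 with its configuration already fixed by acyclic reagent control. This is better than the late ketone reduction of the chosen plan, and A1 needs no diketone or samarium chemistry. Its end game is of similar length; the sequence to A2 is likely longer than that to 32.

Alternative 2: The cut is C1–C2. The Z-alkenyl iodide A4, which already carries epoxide, butenolide and acetate, is converted by CrCl2/catalytic NiCl2 into an alkenylchromium species. This adds to the C1 aldehyde and gives the ten-membered 2Z-en-1-ol A3.
- In its favour: closure is at the least hindered bond, the rigid butenolide and cis-epoxide pre-organise the chain, and only saturation of C2=C3 and the ether-to-methacrylate exchange remain.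
- Against it here: C1 is set during ring closure next to an epimerisable aldehyde α-centre (C10). The C2=C3 alkene must later be saturated in the presence of the butenolide. The allylic epoxide and allylic acetate are exposed to low-valent nickel and chromium. A4 requires the butenolide and five stereocentres on an open chain.
- Comparison: the mechanism is again the Nozaki–Hiyama–Kishi addition, but paid for with a medium-ring closure that the chosen plan avoids.
- Equal or better: both plans leave C1 to substrate control, so they are equal on that point. The end game from A3 is shorter than that from 35, which is better; the price is a longer and less convergent route to A4.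

Alternative 3: The cut is C7–C11 and C8–O. The bromoacetal A6, a cyclodecene with a C7=C8 alkene, gives a C11 radical (Bu3SnH, Et3B, air) that adds 5-exo to C7. The C8 radical is trapped by oxygen, giving the cis-fused acetal A5.
- In its favour: neutral radical conditions tolerate the epoxide, the cis ring fusion is reliable, and the C6 oxygen is used as tether as in the chosen plan.
- Against it here: the step does not make the ten-membered ring, so A6 needs its own macrocyclisation. Oxygen capture at C8 on a flexible ring is poorly face-selective. A5 has sp3 C7 and C11, so acetal oxidation and a difficult dehydrogenation to the tetrasubstituted butenolide must follow. Transannular hydrogen abstraction is also a risk.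
- Comparison: this route builds the lactone on a preformed ring, whereas the chosen plan builds the ring from a preformed bicycle.
- Equal or better: the radical step is milder than the samarium step and avoids any base-sensitive 1,5-diketone, so it is the equal or better on functional-group tolerance. On stereocontrol at C8 and on step economy it is weaker.

Key step: step 22

Remarks on the chemistry (assumptions):
- Locants C1–C13 in all intermediates are those of the target.
- 31 is used as the racemate, so 32–38 are epimer mixtures at the bromine- or C11-bearing carbon (and at C7 in 37/38); they converge at 39.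
- A check of the cleavage substrate and product against the target shows the target geometry at all five carried stereocentres, so no structural correction is needed. Only the C6 descriptor changes (S in 27/32, R in 35–38, S again from 39), because the priority of C7 changes.
- Three design changes are made:
 - The C6 oxygen carries the bromo ester already at the cleavage stage. This saves a silylation and a desilylation and avoids a free α-ketol on the diketone.
 - C8 is set by catalyst-controlled ketone reduction rather than by hydroxylation under weak 1,3-induction.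
 - The epoxy aldehyde is built by olefination. A (Z)-2-methylbut-2-ene-1,4-diol from citraconic anhydride would need a regioselective monoprotection of two nearly equivalent hydroxyls.

## Steps

Step 1
Reactants: 1 (R)-pulegone
Product: 3 methyl pulegenate [methyl (5R)-5-methyl-2-(propan-2-ylidene)cyclopentane-1-carboxylate as C1 epimers], via pulegone dibromide 2 (not isolated)
Conditions: Br2, NaHCO3, Et2O, −10 °C; then NaOMe, MeOH, reflux
Reagents that add atoms: bromine, BrBr (atoms kept only in 2); sodium methoxide, [Na+].[O-]C
Why: Bromine adds to the isopropylidene alkene and methoxide then effects a Favorskii ring contraction (cyclopropanone, alkoxide opening, loss of the second bromide), which re-forms the isopropylidene group on a cyclopentane ester; the methyl-bearing stereocentre, the future C10, is remote from the reacting carbons and is carried unchanged.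

Step 2
Reactants: 3 methyl pulegenate
Product: 5 methyl (2R)-2-methyl-5-oxocyclopentane-1-carboxylate (keto/enol forms), via primary ozonide 4 (not isolated)
Conditions: O3, CH2Cl2/MeOH, −78 °C; then Me2S, −78 °C → rt
Reagents that add atoms: ozone, [O-][O+]=O
Why: Ozonolysis of the only C=C bond (1,3-dipolar cycloaddition, cycloreversion, reduction of the peroxidic fragment) removes the isopropylidene carbon as acetone and leaves the β-keto ester; its ketone carbon is C7, its α-carbon C1 and its ester carbon C2 of the target.

Step 3
Reactants: 5 methyl (2R)-2-methyl-5-oxocyclopentane-1-carboxylate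
Product: 7 methyl (2R)-4-hydroxy-2-methyl-5-oxocyclopentane-1-carboxylate (C1/C4 epimers), via dilithium dienediolate 6 (not isolated)
Conditions: LiN(i-Pr)2 (2.2 equiv), THF, −78 → 0 °C; then 2-(benzenesulfonyl)-3-phenyloxaziridine (1.0 equiv), −78 °C; aq. NH4Cl
Reagents that add atoms: lithium diisopropylamide, [Li+].CC(C)[N-]C(C)C (lithium kept only in 6); 2-(benzenesulfonyl)-3-phenyloxaziridine, O=S(=O)(N1OC1c1ccccc1)c1ccccc1
Why: The β-keto ester dianion reacts at its γ-carbon (C8), the more basic terminus, with the electrophilic oxygen of the N-sulfonyloxaziridine (enolate hydroxylation); one equivalent of oxidant is used so that the remaining stabilised enolate at C1 is not hydroxylated, and the configuration of the new carbinol is irrelevant because step 4 oxidises it.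

Step 4
Reactants: 7 methyl (2R)-4-hydroxy-2-methyl-5-oxocyclopentane-1-carboxylate
Product: 8 methyl (5R)-2-hydroxy-5-methyl-3-oxocyclopent-1-ene-1-carboxylate
Conditions: Dess–Martin periodinane, CH2Cl2, 0 °C → rt
Reagents that add atoms: none
Why: Dess–Martin oxidation of the acyloin gives the 1,2-dione, which rests as the enol conjugated with the ester (a diosphenol); the non-basic medium keeps the C10 methine, now γ to the C8 carbonyl, from epimerising.

Step 5
Reactants: 8 methyl (5R)-2-hydroxy-5-methyl-3-oxocyclopent-1-ene-1-carboxylate
Product: 9 methyl (5R)-5-methyl-3-oxo-2-(trifluoromethanesulfonyloxy)cyclopent-1-ene-1-carboxylate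
Conditions: Tf2O, pyridine, CH2Cl2, −78 → −40 °C
Reagents that add atoms: trifluoromethanesulfonic anhydride, O=S(=O)(OS(=O)(=O)C(F)(F)F)C(F)(F)F
Why: The acidic diosphenol hydroxyl is sulfonylated on oxygen, giving the C7 alkenyl triflate that later serves as the chromium–nickel handle; low temperature and a weak base avoid γ-deprotonation at C10.

Step 6
Reactants: 9 methyl (5R)-5-methyl-3-oxo-2-(trifluoromethanesulfonyloxy)cyclopent-1-ene-1-carboxylate
Product: 10 methyl (3S,5R)-3-hydroxy-5-methyl-2-(trifluoromethanesulfonyloxy)cyclopent-1-ene-1-carboxylate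
Conditions: (R)-2-methyl-CBS-oxazaborolidine (20 mol %), catecholborane, toluene, −78 °C; then MeOH, aq. NaHCO3
Reagents that add atoms: none
Why: Corey–Bakshi–Shibata reduction: the ketone binds the oxazaborolidine boron anti to its larger, triflyloxy-substituted alkenyl arm and takes hydride on the face that gives the (S)-carbinol with the (R)-catalyst; this is also the face anti to the C10 methyl, so catalyst and substrate control are matched and place the C8 oxygen cis to the C10 methyl.

Step 7
Reactants: 10 methyl (3S,5R)-3-hydroxy-5-methyl-2-(trifluoromethanesulfonyloxy)cyclopent-1-ene-1-carboxylate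
Product: 11 methyl (3S,5R)-3-(tert-butyldimethylsilyloxy)-5-methyl-2-(trifluoromethanesulfonyloxy)cyclopent-1-ene-1-carboxylate
Conditions: t-BuMe2SiOTf, 2,6-lutidine, CH2Cl2, −78 °C
Reagents that add atoms: tert-butyldimethylsilyl trifluoromethanesulfonate, CC(C)(C)[Si](C)(C)OS(=O)(=O)C(F)(F)F
Why: Silylation of the secondary allylic alcohol with the silyl triflate and a hindered base is fast at −78 °C and does not touch the alkenyl triflate or the ester.

Step 8
Reactants: 11 methyl (3S,5R)-3-(tert-butyldimethylsilyloxy)-5-methyl-2-(trifluoromethanesulfonyloxy)cyclopent-1-ene-1-carboxylate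
Product: 12 [(3S,5R)-3-(tert-butyldimethylsilyloxy)-5-methyl-2-(trifluoromethanesulfonyloxy)cyclopent-1-en-1-yl]methanol
Conditions: i-Bu2AlH (2.5 equiv), CH2Cl2, −78 °C; aq. potassium sodium tartrate
Reagents that add atoms: none
Why: i-Bu2AlH reduces the conjugated methyl ester to the primary allylic alcohol (C2) at −78 °C; alkenyl triflate and silyl ether are inert to the hydride under these conditions.

Step 9
Reactants: 12 [(3S,5R)-3-(tert-butyldimethylsilyloxy)-5-methyl-2-(trifluoromethanesulfonyloxy)cyclopent-1-en-1-yl]methanol
Product: 14 {[(3S,5R)-3-(tert-butyldimethylsilyloxy)-5-methyl-2-(trifluoromethanesulfonyloxy)cyclopent-1-en-1-yl]methyl}triphenylphosphonium bromide, via allylic bromide 13 (not isolated)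
Conditions: CBr4, PPh3, CH2Cl2, 0 °C; then PPh3, MeCN, 45 °C
Reagents that add atoms: carbon tetrabromide, BrC(Br)(Br)Br; triphenylphosphine, c1ccc(cc1)P(c1ccccc1)c1ccccc1
Why: Appel bromination of the primary allylic alcohol (SN2 on the alkoxyphosphonium ion) and quaternisation of triphenylphosphine by the allylic bromide give the salt in one flask; the secondary silyl ether and the alkenyl triflate are not electrophilic toward the phosphine.

Step 10
Reactants: 15 (tert-butyldimethylsilyloxy)acetaldehyde; 16 ethyl 2-[bis(2,2,2-trifluoroethoxy)phosphoryl]propanoate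
Product: 17 ethyl (2Z)-4-(tert-butyldimethylsilyloxy)-2-methylbut-2-enoate
Conditions: KN(SiMe3)2, 18-crown-6, THF, −78 °C
Reagents that add atoms: none
Why: Still–Gennari olefination: the electron-poor trifluoroethyl phosphonate with a dissociated potassium counter-ion eliminates from the kinetic oxaphosphetane and gives the (Z)-trisubstituted enoate, which places the ester carbon (C3) and the silyloxymethyl carbon (C6) cis, as the cis-epoxide requires; the two ends are differentiated by construction.

Step 11
Reactants: 17 ethyl (2Z)-4-(tert-butyldimethylsilyloxy)-2-methylbut-2-enoate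
Product: 18 (2Z)-4-(tert-butyldimethylsilyloxy)-2-methylbut-2-en-1-ol
Conditions: i-Bu2AlH (2.2 equiv), CH2Cl2, −78 °C; aq. potassium sodium tartrate
Reagents that add atoms: none
Why: 1,2-Reduction of the enoate by i-Bu2AlH gives the allylic alcohol without isomerising the Z alkene or cleaving the silyl ether.

Step 12
Reactants: 18 (2Z)-4-(tert-butyldimethylsilyloxy)-2-methylbut-2-en-1-ol
Product: 19 [(2R,3S)-3-(tert-butyldimethylsilyloxymethyl)-2-methyloxiran-2-yl]methanol
Conditions: Ti(OiPr)4 (10 mol %), D-(−)-diethyl tartrate (12 mol %), t-BuOOH, 4 Å molecular sieves, CH2Cl2, −20 °C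
Reagents that add atoms: tert-butyl hydroperoxide, CC(C)(C)OO
Why: Sharpless asymmetric epoxidation: the tartrate-bound titanium alkoxide delivers the peroxide oxygen to one face of the allylic alcohol; D-(−)-diethyl tartrate gives the (2R,3S)-epoxide (C4 R, C5 S in target numbering), and the Z geometry of the alkene becomes the cis-epoxide.

Step 13
Reactants: 19 [(2R,3S)-3-(tert-butyldimethylsilyloxymethyl)-2-methyloxiran-2-yl]methanol
Product: 20 (2S,3S)-3-(tert-butyldimethylsilyloxymethyl)-2-methyloxirane-2-carbaldehyde
Conditions: Dess–Martin periodinane, NaHCO3, CH2Cl2, 0 °C → rt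
Reagents that add atoms: none
Why: Buffered Dess–Martin oxidation gives the epoxy aldehyde; it has no α-hydrogen (C4 is quaternary), so it can neither epimerise nor enolise in the Wittig step.

Step 14
Reactants: 14 {[(3S,5R)-3-(tert-butyldimethylsilyloxy)-5-methyl-2-(trifluoromethanesulfonyloxy)cyclopent-1-en-1-yl]methyl}triphenylphosphonium bromide; 20 (2S,3S)-3-(tert-butyldimethylsilyloxymethyl)-2-methyloxirane-2-carbaldehyde
Product: 22 diene triflate (4R,5S,8S,10R; C2=C3 as E/Z mixture): the cyclopentenyl triflate of 12 whose C2 is joined as CH=CH to the oxirane carbon C4 of 20, via phosphorus ylide 21 (not isolated)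
Conditions: NaN(SiMe3)2, THF, −78 °C; then 20, −78 → 0 °C
Reagents that add atoms: none
Why: Wittig olefination: deprotonation gives the allylic ylide, which adds to the non-enolisable aldehyde at −78 °C and forms the C2=C3 bond through the oxaphosphetane; the E/Z ratio is immaterial because this alkene is saturated in step 15, and no stereocentre is touched.

Step 15
Reactants: 22 diene triflate
Product: 23 saturated triflate (4R,5S,8S,10R): as 22 with C2–C3 as CH2–CH2
Conditions: 2-nitrobenzenesulfonylhydrazide, Et3N, CH2Cl2, rt
Reagents that add atoms: none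
Why: Diimide, released from the sulfonylhydrazide by triethylamine, transfers H2 in a concerted syn fashion to the 1,2-disubstituted C2=C3 alkene; the tetrasubstituted alkenyl triflate is far slower, and the neutral, metal-free conditions leave the allylic epoxide intact.

Step 16
Reactants: 23 saturated triflate
Product: 24 primary alcohol (4R,5S,8S,10R): as 23 with free C6 hydroxyl
Conditions: HF·pyridine, pyridine, THF, 0 °C
Reagents that add atoms: none
Why: Buffered HF·pyridine removes the primary silyl ether at C6 much faster than the hindered secondary allylic one at C8 (steric discrimination in silyl ether cleavage); the pyridine buffer protects the epoxide.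

Step 17
Reactants: 24 primary alcohol
Product: 25 epoxy aldehyde (4R,5R,8S,10R): as 24 with C6 as CHO
Conditions: Dess–Martin periodinane, NaHCO3, CH2Cl2, 0 °C
Reagents that add atoms: none
Why: Buffered Dess–Martin oxidation gives the cis-α,β-epoxy aldehyde under non-basic conditions that do not epimerise C5.

Step 18
Reactants: 25 epoxy aldehyde
Product: 27 (4R,5S,6S,8S,10R)-8-(tert-butyldimethylsilyloxy)-4,5-epoxy-4,10-dimethylbicyclo[5.3.0]dec-1(7)-en-6-ol, via alkenylchromium dichloride 26 (not isolated)
Conditions: CrCl2 (6 equiv), NiCl2 (5 mol %), DMF/THF, 25 °C, 0.005 M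
Reagents that add atoms: chromium dichloride, Cl[Cr]Cl (atoms kept only in 26)
Why: Nozaki–Hiyama–Kishi reaction: zerovalent nickel inserts into the alkenyl triflate, transmetallation to trivalent chromium gives the alkenylchromium species, and this adds to the aldehyde within the molecule, closing the seven-membered ring (7-exo-trig) at high dilution. Felkin–Anh attack anti to the epoxide C5–O bond places the C6 hydroxyl cis to the epoxide oxygen (6S); epoxide and silyl ether are tolerated.

Step 19
Reactants: 28 DL-serine
Product: 29 2-bromo-3-hydroxypropanoic acid (racemic)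
Conditions: NaNO2, KBr, aq. HBr, −5 → 20 °C
Reagents that add atoms: hydrogen bromide, Br
Why: Diazotisation of the amino acid and replacement of the diazonium group by bromide, with participation of the neighbouring carboxylate, is the standard route from α-amino acids to α-bromo acids; the racemate suffices because this carbon becomes sp2 C11.

Step 20
Reactants: 29 2-bromo-3-hydroxypropanoic acid
Product: 31 2-bromo-3-(tert-butyldimethylsilyloxy)propanoic acid (racemic), via bis-silyl derivative 30 (not isolated)
Conditions: t-BuMe2SiCl (2.3 equiv), imidazole, DMF, 0 °C → rt; then K2CO3, MeOH/H2O, 0 °C; pH 4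
Reagents that add atoms: tert-butyldimethylsilyl chloride, CC(C)(C)[Si](C)(C)Cl
Why: Hydroxyl and carboxyl are both silylated and the labile silyl ester is then cleaved selectively by mild aqueous carbonate, leaving the primary silyl ether, the future C13 oxygen.

Step 21
Reactants: 27 (4R,5S,6S,8S,10R)-8-(tert-butyldimethylsilyloxy)-4,5-epoxy-4,10-dimethylbicyclo[5.3.0]dec-1(7)-en-6-ol; 31 2-bromo-3-(tert-butyldimethylsilyloxy)propanoic acid
Product: 32 (4R,5S,6S,8S,10R)-8-(tert-butyldimethylsilyloxy)-4,5-epoxy-4,10-dimethylbicyclo[5.3.0]dec-1(7)-en-6-yl 2-bromo-3-(tert-butyldimethylsilyloxy)propanoate (epimers at CHBr)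
Conditions: N,N'-diisopropylcarbodiimide, DMAP (10 mol %), CH2Cl2, 0 °C → rt
Reagents that add atoms: none
Why: Carbodiimide esterification with nucleophilic catalysis (Steglich) acylates the hindered C6 carbinol without free alkoxide, so the neighbouring epoxide does not migrate (no Payne rearrangement); with the bromo ester in place before the cleavage, the sensitive diketone never has to be deprotected and acylated.

Step 22
Reactants: 32 bicyclic bromo ester
Product: 35 (4R,5S,6R,8S,10R)-8-(tert-butyldimethylsilyloxy)-4,5-epoxy-4,10-dimethyl-1,7-dioxocyclodecan-6-yl 2-bromo-3-(tert-butyldimethylsilyloxy)propanoate, via primary ozonide 33 (not isolated), via methoxy hydroperoxide 34 (not isolated)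
Conditions: O3, NaHCO3, CH2Cl2/MeOH (5:1), −78 °C (Sudan red end point); then PPh3 (1.2 equiv), −78 → 0 °C
Reagents that add atoms: ozone, [O-][O+]=O; methanol, CO (atoms kept only in 34)
Why: Ozone adds as a 1,3-dipole to the only C=C bond, the electron-rich tetrasubstituted C1=C7 ring-fusion alkene, giving primary ozonide 33, which cleaves to the C7 ketone and a carbonyl oxide at the more electron-rich C1; methanol traps the carbonyl oxide as methoxy hydroperoxide 34, triphenylphosphine reduces it, and the hemiketal loses methanol to give the C1 ketone. The closest known reaction type is the ozonolysis of tetrasubstituted ring-fusion alkenes of fused bicycles (octalins, hydrindenes, hydroazulenes) to medium-ring diketones. No ring is closed by bond formation: the ten-membered carbocycle is unveiled by scission of the bond shared by the five- and the seven-membered ring, so there is no mode of closure to satisfy and no entropic or transannular penalty of a macrocyclisation. No stereocentre is formed; C4, C5, C6, C8 and C10 are carried from 32, where the seven-membered ring fixed the cis-epoxide and C6 and the cyclopentene fixed C8 and C10. The step needs chemoselectivity, which the substrate secures because silyl ethers, epoxide, ester and the C–Br bond are inert to ozone at −78 °C and no other alkene is present; it also needs configurational integrity at C6, C8 and C10, all now α to a ketone, which the bicarbonate buffer, the low temperature and the non-basic reductant secure. Triphenylphosphine is added cold and in slight excess only, so that it reduces the peroxide faster than it can attack the secondary α-bromo ester. The 1,5-diketone can close transannularly by aldol reaction, so it is not stored but taken directly into step 23.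

Step 23
Reactants: 35 ten-membered diketone bromo ester
Product: 37 (4R,5S,6R,8S,10R)-8,13-bis(tert-butyldimethylsilyloxy)-4,5-epoxy-7-hydroxy-1-oxogermacran-12,6-olide (C7/C11 epimers), via samarium enolate 36 (not isolated)
Conditions: SmI2 (2.2 equiv), THF, −78 °C; aq. NH4Cl
Reagents that add atoms: samarium diiodide, I[Sm]I (atoms kept only in 36)
Why: Samarium-mediated intramolecular Reformatsky reaction: two equivalents of divalent samarium reduce the C–Br bond to a trivalent samarium enolate, which adds through a five-membered transition state to the adjacent C7 ketone only (the C1 ketone is out of reach) and closes the γ-lactone. At −78 °C aldol addition should outrun loss of the β-silyloxy group, and the new centres at C7 and C11 are erased in step 24.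

Step 24
Reactants: 37 β-hydroxy lactone
Product: 39 (4R,5S,6S,8S,10R)-8,13-bis(tert-butyldimethylsilyloxy)-4,5-epoxy-1-oxogermacr-7(11)-en-12,6-olide, via tertiary mesylate 38 (not isolated)
Conditions: MsCl, Et3N, DMAP (cat.), CH2Cl2, −20 → 20 °C
Reagents that add atoms: methanesulfonyl chloride, CS(=O)(=O)Cl (atoms kept only in 38)
Why: Sulfene mesylates the tertiary C7 hydroxyl and triethylamine removes the acidic C11 hydrogen, so an E1cB-like elimination gives the conjugated tetrasubstituted butenolide whichever C11 epimer is present. A weak amine base is used because a stronger one would deprotonate C6 and open the epoxide; any transannular hemiketal between the C7 hydroxyl and the C1 ketone is drained through the open form.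

Step 25
Reactants: 39 bis-silyl butenolide
Product: 40 (4R,5S,6S,8S,10R)-4,5-epoxy-8,13-dihydroxy-1-oxogermacr-7(11)-en-12,6-olide
Conditions: HF·pyridine, pyridine, THF, 0 → 20 °C
Reagents that add atoms: none
Why: Fluoride cleaves both silyl ethers; buffered HF·pyridine spares the base-sensitive butenolide and the epoxide, and migration of the lactone to O8 is geometrically impossible across the C7=C11 double bond.

Step 26
Reactants: 40 diol
Product: 41 (4R,5S,6S,8S,10R)-13-acetoxy-4,5-epoxy-8-hydroxy-1-oxogermacr-7(11)-en-12,6-olide
Conditions: AcCl (1.05 equiv), 2,4,6-collidine, CH2Cl2, −78 °C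
Reagents that add atoms: acetyl chloride, CC(Cl)=O
Why: Acetyl chloride with a hindered pyridine base at −78 °C acylates the primary allylic C13 hydroxyl much faster than the secondary C8 hydroxyl flanked by the butenolide (steric discrimination in acylation).

Step 27
Reactants: 41 monoacetate
Product: 42 (4R,5S,6S,8S,10R)-13-acetoxy-4,5-epoxy-8-methacryloyloxy-1-oxogermacr-7(11)-en-12,6-olide
Conditions: methacrylic anhydride, Et3N, DMAP (cat.), BHT, CH2Cl2, 0 °C
Reagents that add atoms: methacrylic anhydride, C=C(C)C(=O)OC(=O)C(C)=C
Why: DMAP-catalysed acylation of the remaining secondary C8 hydroxyl; fast acylation at 0 °C limits acetyl migration from O13 to O8, and the C1 ketone needs no protection.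

Step 28
Reactants: 42 keto diester
Product: 43 (1S,4R,5S,6S,8S,10R)-13-acetoxy-4,5-epoxy-1-hydroxy-8-methacryloyloxygermacr-7(11)-en-12,6-olide (CNP0119405.1)
Conditions: NaBH4, CeCl3·7H2O, MeOH/THF, −78 °C
Reagents that add atoms: none
Why: Luche reduction delivers hydride 1,2 to the only ketone and leaves butenolide, methacrylate, acetate and epoxide alone. Hydride should approach C1 from the ring periphery in the Felkin–Anh sense set by the adjacent C10 stereocentre (C9 anti, methyl inside), which corresponds to the (1S)-carbinol.

## Compound list

1 | (R)-pulegone | C[C@@H]1CCC(=C(C)C)C(=O)C1 | starting material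
2 | pulegone dibromide (C2 epimers) | C[C@@H]1CCC(Br)(C(C)(C)Br)C(=O)C1 | intermediate
3 | methyl (5R)-5-methyl-2-(propan-2-ylidene)cyclopentane-1-carboxylate (methyl pulegenate, C1 epimers) | C[C@@H]1CCC(=C(C)C)C1C(=O)OC | intermediate
4 | primary ozonide of 3 (spiro-1,2,3-trioxolane) | C[C@@H]1CCC2(OOOC2(C)C)C1C(=O)OC | intermediate
5 | methyl (2R)-2-methyl-5-oxocyclopentane-1-carboxylate | C[C@@H]1CCC(=O)C1C(=O)OC | intermediate
6 | dilithium dienediolate of 5 | COC(O[Li])=C1[C@H](C)CC=C1O[Li] | intermediate
7 | methyl (2R)-4-hydroxy-2-methyl-5-oxocyclopentane-1-carboxylate (C1/C4 epimers) | C[C@@H]1CC(O)C(=O)C1C(=O)OC | intermediate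
8 | methyl (5R)-2-hydroxy-5-methyl-3-oxocyclopent-1-ene-1-carboxylate | C[C@@H]1CC(=O)C(O)=C1C(=O)OC | intermediate
9 | methyl (5R)-5-methyl-3-oxo-2-(trifluoromethanesulfonyloxy)cyclopent-1-ene-1-carboxylate | C[C@@H]1CC(=O)C(OS(=O)(=O)C(F)(F)F)=C1C(=O)OC | intermediate
10 | methyl (3S,5R)-3-hydroxy-5-methyl-2-(trifluoromethanesulfonyloxy)cyclopent-1-ene-1-carboxylate | C[C@@H]1C[C@H](O)C(OS(=O)(=O)C(F)(F)F)=C1C(=O)OC | intermediate
11 | methyl (3S,5R)-3-(tert-butyldimethylsilyloxy)-5-methyl-2-(trifluoromethanesulfonyloxy)cyclopent-1-ene-1-carboxylate | C[C@@H]1C[C@H](O[Si](C)(C)C(C)(C)C)C(OS(=O)(=O)C(F)(F)F)=C1C(=O)OC | intermediate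
12 | [(3S,5R)-3-(tert-butyldimethylsilyloxy)-5-methyl-2-(trifluoromethanesulfonyloxy)cyclopent-1-en-1-yl]methanol | C[C@@H]1C[C@H](O[Si](C)(C)C(C)(C)C)C(OS(=O)(=O)C(F)(F)F)=C1CO | intermediate
13 | allylic bromide of 12 | C[C@@H]1C[C@H](O[Si](C)(C)C(C)(C)C)C(OS(=O)(=O)C(F)(F)F)=C1CBr | intermediate
14 | {[(3S,5R)-3-(tert-butyldimethylsilyloxy)-5-methyl-2-(trifluoromethanesulfonyloxy)cyclopent-1-en-1-yl]methyl}triphenylphosphonium bromide | C[C@@H]1C[C@H](O[Si](C)(C)C(C)(C)C)C(OS(=O)(=O)C(F)(F)F)=C1C[P+](c1ccccc1)(c1ccccc1)c1ccccc1.[Br-] | intermediate
15 | (tert-butyldimethylsilyloxy)acetaldehyde | CC(C)(C)[Si](C)(C)OCC=O | starting material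
16 | ethyl 2-[bis(2,2,2-trifluoroethoxy)phosphoryl]propanoate | CCOC(=O)C(C)P(=O)(OCC(F)(F)F)OCC(F)(F)F | starting material
17 | ethyl (2Z)-4-(tert-butyldimethylsilyloxy)-2-methylbut-2-enoate | CCOC(=O)/C(C)=C\CO[Si](C)(C)C(C)(C)C | intermediate
18 | (2Z)-4-(tert-butyldimethylsilyloxy)-2-methylbut-2-en-1-ol | OC/C(C)=C\CO[Si](C)(C)C(C)(C)C | intermediate
19 | [(2R,3S)-3-(tert-butyldimethylsilyloxymethyl)-2-methyloxiran-2-yl]methanol | OC[C@@]1(C)O[C@H]1CO[Si](C)(C)C(C)(C)C | intermediate
20 | (2S,3S)-3-(tert-butyldimethylsilyloxymethyl)-2-methyloxirane-2-carbaldehyde | O=C[C@@]1(C)O[C@H]1CO[Si](C)(C)C(C)(C)C | intermediate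
21 | phosphorus ylide from 14 | C[C@@H]1C[C@H](O[Si](C)(C)C(C)(C)C)C(OS(=O)(=O)C(F)(F)F)=C1C=P(c1ccccc1)(c1ccccc1)c1ccccc1 | intermediate
22 | diene triflate (4R,5S,8S,10R; C2=C3 E/Z) | C[C@@H]1C[C@H](O[Si](C)(C)C(C)(C)C)C(OS(=O)(=O)C(F)(F)F)=C1C=C[C@@]1(C)O[C@H]1CO[Si](C)(C)C(C)(C)C | intermediate
23 | saturated triflate (4R,5S,8S,10R), C6 silyl ether | C[C@@H]1C[C@H](O[Si](C)(C)C(C)(C)C)C(OS(=O)(=O)C(F)(F)F)=C1CC[C@@]1(C)O[C@H]1CO[Si](C)(C)C(C)(C)C | intermediate
24 | primary alcohol (4R,5S,8S,10R), free C6 hydroxyl | C[C@@H]1C[C@H](O[Si](C)(C)C(C)(C)C)C(OS(=O)(=O)C(F)(F)F)=C1CC[C@@]1(C)O[C@H]1CO | intermediate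
25 | epoxy aldehyde (4R,5R,8S,10R), C6 aldehyde | C[C@@H]1C[C@H](O[Si](C)(C)C(C)(C)C)C(OS(=O)(=O)C(F)(F)F)=C1CC[C@@]1(C)O[C@H]1C=O | intermediate
26 | alkenylchromium dichloride from 25 | C[C@@H]1C[C@H](O[Si](C)(C)C(C)(C)C)C([Cr](Cl)Cl)=C1CC[C@@]1(C)O[C@H]1C=O | intermediate
27 | (4R,5S,6S,8S,10R)-8-(tert-butyldimethylsilyloxy)-4,5-epoxy-4,10-dimethylbicyclo[5.3.0]dec-1(7)-en-6-ol | CC(C)(C)[Si](C)(C)O[C@H]1C[C@@H](C)C2=C1[C@H](O)[C@@H]1O[C@]1(C)CC2 | intermediate
28 | DL-serine | NC(CO)C(=O)O | starting material
29 | 2-bromo-3-hydroxypropanoic acid (racemic) | OCC(Br)C(=O)O | intermediate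
30 | tert-butyldimethylsilyl 2-bromo-3-(tert-butyldimethylsilyloxy)propanoate | CC(C)(C)[Si](C)(C)OCC(Br)C(=O)O[Si](C)(C)C(C)(C)C | intermediate
31 | 2-bromo-3-(tert-butyldimethylsilyloxy)propanoic acid (racemic) | CC(C)(C)[Si](C)(C)OCC(Br)C(=O)O | intermediate
32 | key-step precursor: C6 2-bromo-3-(tert-butyldimethylsilyloxy)propanoate of 27 (4R,5S,6S,8S,10R; CHBr epimers) | CC(C)(C)[Si](C)(C)O[C@H]1C[C@@H](C)C2=C1[C@H](OC(=O)C(Br)CO[Si](C)(C)C(C)(C)C)[C@@H]1O[C@]1(C)CC2 | intermediate
33 | primary ozonide of 32 (1,2,3-trioxolane across C1–C7) | CC(C)(C)[Si](C)(C)O[C@H]1C[C@@H](C)C23OOOC13[C@H](OC(=O)C(Br)CO[Si](C)(C)C(C)(C)C)[C@@H]1O[C@]1(C)CC2 | intermediate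
34 | C1 methoxy hydroperoxide, C7 ketone | CC(C)(C)[Si](C)(C)O[C@H]1C[C@@H](C)C(OC)(OO)CC[C@@]2(C)O[C@H]2[C@@H](OC(=O)C(Br)CO[Si](C)(C)C(C)(C)C)C1=O | intermediate
35 | key-step product: ten-membered 1,7-diketone (4R,5S,6R,8S,10R), C6 bromo ester, C8 silyl ether | CC(C)(C)[Si](C)(C)O[C@H]1C[C@@H](C)C(=O)CC[C@@]2(C)O[C@H]2[C@@H](OC(=O)C(Br)CO[Si](C)(C)C(C)(C)C)C1=O | intermediate
36 | samarium enolate from 35 | CC(C)(C)[Si](C)(C)O[C@H]1C[C@@H](C)C(=O)CC[C@@]2(C)O[C@H]2[C@@H](OC(O[Sm](I)I)=CCO[Si](C)(C)C(C)(C)C)C1=O | intermediate
37 | 8,13-bis(tert-butyldimethylsilyloxy)-4,5-epoxy-7-hydroxy-1-oxogermacran-12,6-olide (C7/C11 epimers) | CC(C)(C)[Si](C)(C)O[C@H]1C[C@@H](C)C(=O)CC[C@@]2(C)O[C@H]2[C@H]2OC(=O)C(CO[Si](C)(C)C(C)(C)C)C12O | intermediate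
38 | C7 mesylate of 37 | CC(C)(C)[Si](C)(C)O[C@H]1C[C@@H](C)C(=O)CC[C@@]2(C)O[C@H]2[C@H]2OC(=O)C(CO[Si](C)(C)C(C)(C)C)C12OS(C)(=O)=O | intermediate
39 | (4R,5S,6S,8S,10R)-8,13-bis(tert-butyldimethylsilyloxy)-4,5-epoxy-1-oxogermacr-7(11)-en-12,6-olide | CC(C)(C)[Si](C)(C)O[C@H]1C[C@@H](C)C(=O)CC[C@@]2(C)O[C@H]2[C@H]2OC(=O)C(CO[Si](C)(C)C(C)(C)C)=C12 | intermediate
40 | (4R,5S,6S,8S,10R)-4,5-epoxy-8,13-dihydroxy-1-oxogermacr-7(11)-en-12,6-olide | O[C@H]1C[C@@H](C)C(=O)CC[C@@]2(C)O[C@H]2[C@H]2OC(=O)C(CO)=C12 | intermediate
41 | (4R,5S,6S,8S,10R)-13-acetoxy-4,5-epoxy-8-hydroxy-1-oxogermacr-7(11)-en-12,6-olide | O[C@H]1C[C@@H](C)C(=O)CC[C@@]2(C)O[C@H]2[C@H]2OC(=O)C(COC(C)=O)=C12 | intermediate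
42 | (4R,5S,6S,8S,10R)-13-acetoxy-4,5-epoxy-8-methacryloyloxy-1-oxogermacr-7(11)-en-12,6-olide | C=C(C)C(=O)O[C@H]1C[C@@H](C)C(=O)CC[C@@]2(C)O[C@H]2[C@H]2OC(=O)C(COC(C)=O)=C12 | intermediate
43 | (1S,4R,5S,6S,8S,10R)-13-acetoxy-4,5-epoxy-1-hydroxy-8-methacryloyloxygermacr-7(11)-en-12,6-olide (CNP0119405.1) | C=C(C)C(=O)O[C@H]1C[C@@H](C)[C@@H](O)CC[C@@]2(C)O[C@H]2[C@H]2OC(=O)C(COC(C)=O)=C12 | target

## Step count and least certain steps

Total step count: 28 steps. Longest linear sequence: 22 steps from 1 (steps 1–9, 14–18, 21–28). The side branches are steps 10–13 (four steps to 20) and steps 19–20 (two steps to 31).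

Step 22 (key step). The peroxidic intermediates of a hindered, doubly allylic-oxygenated tetrasubstituted alkene may collapse slowly or rearrange instead of being reduced cleanly. The 1,5-diketone may also undergo transannular aldol closure or epimerise at C6, C8 or C10 during work-up, and the reductant may attack the α-bromo ester. The fallback avoids peroxides and reductant altogether by a stepwise dihydroxylation–glycol cleavage. It sets out from 32: OsO4 (stoichiometric, pyridine, then aq. NaHSO3) should add to the same alkene to give the cis-1,7-diol F1. Pb(OAc)4 (CH2Cl2, NaHCO3, 0 °C) should then cleave the ditertiary glycol under neutral conditions, and the route is rejoined at 35.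

Step 23. The samarium enolate may lose its β-silyloxy group before it adds, or divalent samarium may reduce the α-acyloxy ketone (ketyl formation, transannular pinacol coupling with C1, or loss of the C6 oxygen). The fallback replaces the reductive aldol–dehydration by an olefination and so also bypasses 37, 38 and step 24. It sets out from 27, which is esterified (carbodiimide, DMAP) with the phosphonate acid F2 to give the phosphonate ester F3. Ozonolysis as in step 22 gives the diketone phosphonate F4. An intramolecular Horner–Wadsworth–Emmons reaction under mild conditions (LiCl, i-Pr2NEt, MeCN, 0 °C) forms C7=C11 directly, and the route is rejoined at 39.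

Step 18. Facial selectivity at C6 may be poor, because the cyclic transition state need not follow the open-chain Felkin–Anh preference, and the alkenylchromium species may be protonated before it cyclises. The fallback moves the control of C6 from C–C bond formation to hydride delivery. It sets out from 25: if the ring closure gives mainly the C6 epimer F5, this is oxidised (Dess–Martin periodinane, NaHCO3) to the enone F6. LiBH(s-Bu)3 (THF, −78 °C) should then deliver hydride anti to both the epoxide oxygen and the C8 silyloxy group, and the route is rejoined at 27.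

Step 3. Oxygenation may occur at C1 instead of C8, the residual enolate may add to the sulfonimine by-product, or the dianion may form incompletely. The fallback uses a Rubottom oxidation and sets out from 5. The dianion is silylated (LiN(i-Pr)2, Me3SiCl) to the bis(trimethylsilyl) dienol ether F7, whose electron-rich terminal enol ether is epoxidised by dimethyldioxirane (acetone, −40 °C). Methanolysis with citric acid returns the route at 7.

Step 28. Facial selectivity of hydride delivery may be poor, since the conformation of the ten-membered ring may override the 1,2-induction from C10. The fallback sets C1 by inversion instead of by facial selection and sets out from 42. If the reduction gives mainly the (1R)-epimer F8, Mitsunobu esterification with formic acid (PPh3, diisopropyl azodicarboxylate) should give the (1S)-formate F9. Selective methanolysis of the formate (KHCO3, MeOH, 0 °C), which is far faster than that of the acetate or the methacrylate, returns the route at 43.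

## Further compounds

F1 | step 22 | cis-1,7-diol of 32 (C1/C7 configuration from syn addition, not assigned) | CC(C)(C)[Si](C)(C)O[C@H]1C[C@@H](C)C2(O)CC[C@@]3(C)O[C@H]3[C@@H](OC(=O)C(Br)CO[Si](C)(C)C(C)(C)C)C12O
F2 | step 23 | 2-(diethoxyphosphoryl)-3-(tert-butyldimethylsilyloxy)propanoic acid | CCOP(=O)(OCC)C(CO[Si](C)(C)C(C)(C)C)C(=O)O
F3 | step 23 | C6 phosphonate ester of 27 | CC(C)(C)[Si](C)(C)O[C@H]1C[C@@H](C)C2=C1[C@H](OC(=O)C(CO[Si](C)(C)C(C)(C)C)P(=O)(OCC)OCC)[C@@H]1O[C@]1(C)CC2
F4 | step 23 | ten-membered 1,7-diketone with C6 phosphonate ester | CC(C)(C)[Si](C)(C)O[C@H]1C[C@@H](C)C(=O)CC[C@@]2(C)O[C@H]2[C@@H](OC(=O)C(CO[Si](C)(C)C(C)(C)C)P(=O)(OCC)OCC)C1=O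
F5 | step 18 | C6 epimer of 27 | CC(C)(C)[Si](C)(C)O[C@H]1C[C@@H](C)C2=C1[C@@H](O)[C@@H]1O[C@]1(C)CC2
F6 | step 18 | C6 enone from F5 | CC(C)(C)[Si](C)(C)O[C@H]1C[C@@H](C)C2=C1C(=O)[C@@H]1O[C@]1(C)CC2
F7 | step 3 | bis(trimethylsilyl) dienol ether of 5 | COC(O[Si](C)(C)C)=C1[C@H](C)CC=C1O[Si](C)(C)C
F8 | step 28 | (1R)-epimer of 43 | C=C(C)C(=O)O[C@H]1C[C@@H](C)[C@H](O)CC[C@@]2(C)O[C@H]2[C@H]2OC(=O)C(COC(C)=O)=C12
F9 | step 28 | (1S)-formate of 43 | C=C(C)C(=O)O[C@H]1C[C@@H](C)[C@@H](OC=O)CC[C@@]2(C)O[C@H]2[C@H]2OC(=O)C(COC(C)=O)=C12
A1 | alternative 1 | protected germacranolide core (C8 PMB ether, C1 and C13 silyl ethers) | COc1ccc(CO[C@H]2C[C@@H](C)[C@@H](O[Si](C)(C)C(C)(C)C)CC[C@@]3(C)O[C@H]3[C@H]3OC(=O)C(CO[Si](C)(C)C(C)(C)C)=C23)cc1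
A2 | alternative 1 | open-chain Z β-triflyloxy enoate with C6 epoxy aldehyde | COC(=O)/C(CO[Si](C)(C)C(C)(C)C)=C(\OS(=O)(=O)C(F)(F)F)[C@@H](OCc1ccc(OC)cc1)C[C@@H](C)[C@@H](O[Si](C)(C)C(C)(C)C)CC[C@@]1(C)O[C@H]1C=O
A3 | alternative 2 | ten-membered 2Z-en-1-ol, C8 PMB ether | COc1ccc(CO[C@H]2C[C@@H](C)[C@@H](O)/C=C\[C@@]3(C)O[C@H]3[C@H]3OC(=O)C(COC(C)=O)=C23)cc1
A4 | alternative 2 | open-chain Z-alkenyl iodide with C1 aldehyde and butenolide in place | I/C=C\[C@@]1(C)O[C@H]1[C@H]1OC(=O)C(COC(C)=O)=C1[C@@H](OCc1ccc(OC)cc1)C[C@@H](C)C=O
A5 | alternative 3 | cis-fused bicyclic acetal with C8 hydroxyl (epimers at C11 and the acetal carbon) | CCOC1O[C@H]2[C@@H](C1CO[Si](C)(C)C(C)(C)C)[C@@H](O)C[C@@H](C)[C@@H](OCc3ccc(OC)cc3)CC[C@@]3(C)O[C@@H]23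
A6 | alternative 3 | cyclodec-7-ene bromoacetal on the C6 oxygen (C1 PMB ether, 4,5-epoxide) | CCOC(O[C@H]1C=CC[C@@H](C)[C@@H](OCc2ccc(OC)cc2)CC[C@@]2(C)O[C@@H]12)C(Br)CO[Si](C)(C)C(C)(C)C
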